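**Plan**

1. Feature: in the outer dihydrobenzofuran on ring B (O1′, C2′, C3′) the two aryl-bearing carbons are neighbours: C2′, bound to O1′, holds the 2,4-dihydroxyphenyl ring and C3′, bound to ring B, holds the 3,5-dihydroxyphenyl ring. C2′–C3′ is therefore the bond a diaryl carbene centred on C3′ makes by inserting into the benzylic C–H of an O1′ benzyl ether. The inner ring on ring A (O1, C2, C3) repeats the pattern with ring B as the C2 aryl group.
2. Cuts, in retrosynthetic order: nine O–CH3 bonds; ring A C6–vinyl (Heck); C2–C3 (second insertion) and O1–C2 (Mitsunobu); C7′–CH2 (formylation of an aryl bromide); C2′–C3′ (key insertion) and O1′–C2′ (Mitsunobu); the C3–aryl and C3′–aryl bonds (additions of one Grignard reagent) and C3′–C3a′ (ortho-formylation of a phenol).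
3. Forward: ring B benzophenone hydrazone → outer dihydrofuran ring (step 7) → C7′ bromide to CH2OH → ether with the ring A hydroxybenzophenone → inner dihydrofuran ring (step 14) → both rings to trans → stilbene → free phenols.
4. Stereochemistry: Rh2(PTAD)4 sets C3′ and then C3 as S. C2′ and C2 are formed cis (R) and are turned to trans (S) by reversible acid ionisation of the benzylic C–O bonds, giving 2S,3S,2′S,3′S. The alkene is E from the Heck reaction.

Key step: step 7

Assumption: the same enantiomer of Rh2(PTAD)4, dirhodium tetrakis(N-phthaloyl-1-adamantylglycinate), is taken to give the S configuration at the carbene-derived carbon in steps 7 and 14 (both substrates have the same local topology); the sense of induction is to be established on the first insertion.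

**Route**

Step 1
Reactants: 1 2-bromo-5-methoxyphenol
Product: 3 3-bromo-2-hydroxy-6-methoxybenzaldehyde, via hydroxymethylphenol 2 (not isolated)
Conditions: MgCl2, Et3N, (CH2O)n, THF, reflux; aq HCl work-up
Reagents that add atoms: paraformaldehyde (as formaldehyde), C=O
Why: Magnesium phenoxide-directed ortho-formylation (Casnati–Skattebøl reaction) can only take place at the one free position ortho to the hydroxyl, which lies between the two oxygens, and the hydroxymethyl intermediate is oxidised in the flask by a second equivalent of formaldehyde.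

Step 2
Reactants: 3 3-bromo-2-hydroxy-6-methoxybenzaldehyde; 4 2,4-dimethoxybenzyl alcohol
Product: 5 3-bromo-2-[(2,4-dimethoxyphenyl)methoxy]-6-methoxybenzaldehyde
Conditions: PPh3, DIAD, THF, 0 °C → rt
Reagents that add atoms: none
Why: Mitsunobu etherification of the acidic salicylaldehyde phenol with a primary benzylic alcohol installs the future C2′ carbon without recourse to the unstable 2,4-dimethoxybenzyl halides.

Step 3
Reactants: 6 1-bromo-3,5-dimethoxybenzene
Product: 7 3,5-dimethoxyphenylmagnesium bromide (titrated stock solution in THF, kept under argon)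
Conditions: Mg turnings, I2 (cat.), THF, 50 °C
Reagents that add atoms: magnesium, [Mg]
Why: Grignard reagent formation by oxidative insertion of magnesium into the aryl C–Br bond is routine for this electron-rich bromide, and the reagent is made once in an amount that serves both step 4 and step 9.

Step 4
Reactants: 5 3-bromo-2-[(2,4-dimethoxyphenyl)methoxy]-6-methoxybenzaldehyde; 7 3,5-dimethoxyphenylmagnesium bromide
Product: 8 rac-{3-bromo-2-[(2,4-dimethoxyphenyl)methoxy]-6-methoxyphenyl}(3,5-dimethoxyphenyl)methanol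
Conditions: 7 (THF solution), THF, 0 °C → rt; H2O
Reagents that add atoms: none
Why: Grignard 1,2-addition to the aldehyde should leave the aryl bromide and the benzyl ether of 5 untouched at 0 °C; the carbinol centre is racemic and is removed in the next step.

Step 5
Reactants: 8 rac-{3-bromo-2-[(2,4-dimethoxyphenyl)methoxy]-6-methoxyphenyl}(3,5-dimethoxyphenyl)methanol
Product: 9 {3-bromo-2-[(2,4-dimethoxyphenyl)methoxy]-6-methoxyphenyl}(3,5-dimethoxyphenyl)methanone
Conditions: Dess–Martin periodinane, CH2Cl2, rt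
Reagents that add atoms: none
Why: Dess–Martin oxidation of a diarylmethanol to the benzophenone runs under nearly neutral conditions that the acid-labile dimethoxybenzyl ether should tolerate.

Step 6
Reactants: 9 {3-bromo-2-[(2,4-dimethoxyphenyl)methoxy]-6-methoxyphenyl}(3,5-dimethoxyphenyl)methanone
Product: 10 [{3-bromo-2-[(2,4-dimethoxyphenyl)methoxy]-6-methoxyphenyl}(3,5-dimethoxyphenyl)methylidene]hydrazine (E/Z mixture)
Conditions: N2H4·H2O (excess), AcOH (cat.), n-BuOH, 110 °C
Reagents that add atoms: hydrazine, NN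
Why: Acid-catalysed hydrazone condensation of a diaryl ketone; the carbonyl is flanked by two ortho oxygen substituents, so heat and a large excess of hydrazine are used, the excess also suppressing azine formation.

Step 7
Reactants: 10 [{3-bromo-2-[(2,4-dimethoxyphenyl)methoxy]-6-methoxyphenyl}(3,5-dimethoxyphenyl)methylidene]hydrazine
Product: 12 (2R,3S)-7-bromo-2-(2,4-dimethoxyphenyl)-3-(3,5-dimethoxyphenyl)-4-methoxy-2,3-dihydro-1-benzofuran (cis), via diazo compound 11 (not isolated)
Conditions: MnO2, MeCN, 0 °C; filter; Rh2(PTAD)4 (1 mol %, enantiomer chosen for the configuration of 12), MeCN, 0 °C → rt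
Reagents that add atoms: none
Why: MnO2 dehydrogenates the hydrazone to diaryldiazomethane 11, from which the divalent rhodium carboxylate expels N2 to give a donor/donor rhodium carbene at the future C3′. The carbene carbon takes the benzylic hydrogen of the O1′–CH2 group five atoms away in a hydride-transfer-like, highly asynchronous three-centre insertion and bonds to that carbon, creating C2′–C3′; the closest known reaction type is the dirhodium-catalysed enantioselective C–H insertion of carbenes from 2-benzyloxybenzophenone hydrazones to cis-2,3-diaryl-2,3-dihydrobenzofurans. The dihydrofuran ring closes as a 1,5-insertion, the five-membered transition structure being the only unstrained one open to the tether C3′–C3a′–C7a′–O1′–C2′. C3′ is set by the chiral pocket of the PTAD ligands, which selects one face of the carbene, and C2′ follows as the cis isomer because C–C bond formation outruns rotation at the developing oxocarbenium carbon. The step needs site selectivity for the OCH2Ar hydrogen over the equally placed OCH3 hydrogens on the other ortho oxygen, and chemoselectivity over azine or dimer formation; the first is secured by the far more hydridic secondary C–H flanked by O1′ and the 2,4-dimethoxyphenyl ring, the second by the two aryl donors that tame the carbene and by slow exposure of the diazo compound to the catalyst.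

Step 8
Reactants: 12 (2R,3S)-7-bromo-2-(2,4-dimethoxyphenyl)-3-(3,5-dimethoxyphenyl)-4-methoxy-2,3-dihydro-1-benzofuran
Product: 15 [(2R,3S)-2-(2,4-dimethoxyphenyl)-3-(3,5-dimethoxyphenyl)-4-methoxy-2,3-dihydro-1-benzofuran-7-yl]methanol, via aryllithium 13 (not isolated), via aldehyde 14 (not isolated)
Conditions: n-BuLi, THF, −78 °C; DMF, −78 → 0 °C; then MeOH, NaBH4, 0 °C
Reagents that add atoms: N,N-dimethylformamide, CN(C)C=O
Why: Bromine–lithium exchange at −78 °C is faster than deprotonation of the ring C–H bonds, the aryllithium is formylated with DMF (Bouveault aldehyde synthesis) and the aldehyde is reduced in the same flask by NaBH4, none of which touches C2′ or C3′.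

Step 9
Reactants: 16 4-bromo-2,6-dimethoxybenzaldehyde; 7 3,5-dimethoxyphenylmagnesium bromide
Product: 17 rac-(4-bromo-2,6-dimethoxyphenyl)(3,5-dimethoxyphenyl)methanol
Conditions: 7 (THF solution), THF, 0 °C → rt; H2O
Reagents that add atoms: none
Why: Grignard 1,2-addition to the aldehyde, with the aryl bromide of 16 inert to the arylmagnesium reagent at 0 °C; the racemic carbinol centre is removed in the next step.

Step 10
Reactants: 17 rac-(4-bromo-2,6-dimethoxyphenyl)(3,5-dimethoxyphenyl)methanol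
Product: 18 (4-bromo-2,6-dimethoxyphenyl)(3,5-dimethoxyphenyl)methanone
Conditions: Dess–Martin periodinane, CH2Cl2, rt
Reagents that add atoms: none
Why: Dess–Martin oxidation of a diarylmethanol to the benzophenone, as in step 5.

Step 11
Reactants: 18 (4-bromo-2,6-dimethoxyphenyl)(3,5-dimethoxyphenyl)methanone
Product: 19 (4-bromo-2-hydroxy-6-methoxyphenyl)(3,5-dimethoxyphenyl)methanone
Conditions: BCl3, CH2Cl2, −78 → 0 °C; H2O
Reagents that add atoms: none
Why: Chelation-controlled Lewis acid demethylation cleaves only a methoxy group ortho to the carbonyl; the two such groups of 18 are equivalent and the boron chelate formed after the first cleavage should protect the second, so one phenol results.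

Step 12
Reactants: 15 [(2R,3S)-2-(2,4-dimethoxyphenyl)-3-(3,5-dimethoxyphenyl)-4-methoxy-2,3-dihydro-1-benzofuran-7-yl]methanol; 19 (4-bromo-2-hydroxy-6-methoxyphenyl)(3,5-dimethoxyphenyl)methanone
Product: 20 (4-bromo-2-{[(2R,3S)-2-(2,4-dimethoxyphenyl)-3-(3,5-dimethoxyphenyl)-4-methoxy-2,3-dihydro-1-benzofuran-7-yl]methoxy}-6-methoxyphenyl)(3,5-dimethoxyphenyl)methanone
Conditions: PPh3, DIAD, THF, 0 °C → rt
Reagents that add atoms: none
Why: Mitsunobu etherification joins the two fragments through O1–C2 and uses the ortho- and para-oxygenated benzylic alcohol as such, since the corresponding halide would ionise too readily to be handled.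

Step 13
Reactants: 20 (4-bromo-2-{[(2R,3S)-2-(2,4-dimethoxyphenyl)-3-(3,5-dimethoxyphenyl)-4-methoxy-2,3-dihydro-1-benzofuran-7-yl]methoxy}-6-methoxyphenyl)(3,5-dimethoxyphenyl)methanone
Product: 21 [(4-bromo-2-{[(2R,3S)-2-(2,4-dimethoxyphenyl)-3-(3,5-dimethoxyphenyl)-4-methoxy-2,3-dihydro-1-benzofuran-7-yl]methoxy}-6-methoxyphenyl)(3,5-dimethoxyphenyl)methylidene]hydrazine (E/Z mixture)
Conditions: N2H4·H2O (excess), AcOH (cat.), n-BuOH, 110 °C
Reagents that add atoms: hydrazine, NN
Why: Hydrazone condensation as in step 6; the hydrazine-buffered medium is too weakly acidic to ionise the benzylic C2′–O1′ bond of the outer ring.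

Step 14
Reactants: 21 [(4-bromo-2-{[(2R,3S)-2-(2,4-dimethoxyphenyl)-3-(3,5-dimethoxyphenyl)-4-methoxy-2,3-dihydro-1-benzofuran-7-yl]methoxy}-6-methoxyphenyl)(3,5-dimethoxyphenyl)methylidene]hydrazine
Product: 23 (2R,3S)-6-bromo-2-[(2R,3S)-2-(2,4-dimethoxyphenyl)-3-(3,5-dimethoxyphenyl)-4-methoxy-2,3-dihydro-1-benzofuran-7-yl]-3-(3,5-dimethoxyphenyl)-4-methoxy-2,3-dihydro-1-benzofuran (both rings cis), via diazo compound 22 (not isolated)
Conditions: MnO2, MeCN, 0 °C; filter; Rh2(PTAD)4 (1 mol %, enantiomer as required for 23), MeCN, 0 °C → rt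
Reagents that add atoms: none
Why: The same donor/donor rhodium carbene 1,5-C–H insertion as in step 7, now into the O1–CH2 hydrogen activated by O1 and the electron-rich ring B, closes the inner ring; the catalyst should set C3 as S and the insertion geometry C2 as cis (R), the outer-ring stereocentres being too remote to override catalyst control.

Step 15
Reactants: 23 (2R,3S)-6-bromo-2-[(2R,3S)-2-(2,4-dimethoxyphenyl)-3-(3,5-dimethoxyphenyl)-4-methoxy-2,3-dihydro-1-benzofuran-7-yl]-3-(3,5-dimethoxyphenyl)-4-methoxy-2,3-dihydro-1-benzofuran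
Product: 24 (2S,3S)-6-bromo-2-[(2S,3S)-2-(2,4-dimethoxyphenyl)-3-(3,5-dimethoxyphenyl)-4-methoxy-2,3-dihydro-1-benzofuran-7-yl]-3-(3,5-dimethoxyphenyl)-4-methoxy-2,3-dihydro-1-benzofuran (both rings trans)
Conditions: TFA, CH2Cl2 (0.01 M), 0 °C → rt
Reagents that add atoms: none
Why: Acid-mediated cis-to-trans epimerisation of 2-aryl-2,3-dihydrobenzofurans: protonation reversibly ionises C2–O1 and C2′–O1′ to benzylic cations carrying ortho and para oxygen donors (ring B for C2, the 2,4-dimethoxyphenyl ring for C2′), and re-closure should give the more stable trans rings while C3 and C3′, not involved in the ionisation, keep the catalyst-derived configuration; one acid treatment for both rings keeps the exposure short.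

Step 16
Reactants: 24 (2S,3S)-6-bromo-2-[(2S,3S)-2-(2,4-dimethoxyphenyl)-3-(3,5-dimethoxyphenyl)-4-methoxy-2,3-dihydro-1-benzofuran-7-yl]-3-(3,5-dimethoxyphenyl)-4-methoxy-2,3-dihydro-1-benzofuran; 25 4-methoxystyrene
Product: 26 (2S,3S)-2-[(2S,3S)-2-(2,4-dimethoxyphenyl)-3-(3,5-dimethoxyphenyl)-4-methoxy-2,3-dihydro-1-benzofuran-7-yl]-3-(3,5-dimethoxyphenyl)-4-methoxy-6-[(E)-2-(4-methoxyphenyl)ethenyl]-2,3-dihydro-1-benzofuran
Conditions: Pd2(dba)3, [HP(t-Bu)3]BF4, Cy2NMe, 1,4-dioxane, 90 °C
Reagents that add atoms: none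
Why: Mizoroki–Heck reaction of the aryl bromide under zerovalent palladium and tri-tert-butylphosphine gives the E-stilbene by syn carbopalladation and syn β-hydride elimination; the basic medium leaves the trans dihydrobenzofurans untouched.

Step 17
Reactants: 26 (2S,3S)-2-[(2S,3S)-2-(2,4-dimethoxyphenyl)-3-(3,5-dimethoxyphenyl)-4-methoxy-2,3-dihydro-1-benzofuran-7-yl]-3-(3,5-dimethoxyphenyl)-4-methoxy-6-[(E)-2-(4-methoxyphenyl)ethenyl]-2,3-dihydro-1-benzofuran
Product: 27 gnetumontanin B
Conditions: BBr3, CH2Cl2, −78 °C → rt; MeOH, H2O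
Reagents that add atoms: none
Why: BBr3 ether cleavage should remove all nine aryl methyl groups; any reversible opening of the benzylic C2–O bonds under the Lewis acid returns to the trans rings, which are the thermodynamic isomers, and the stilbene sits meta to both ring A oxygens with no aryl nucleophile placed to cyclise onto it.

**Compound list**

1 | 2-bromo-5-methoxyphenol | COc1ccc(Br)c(O)c1 | starting material
2 | 6-bromo-2-(hydroxymethyl)-3-methoxyphenol (present as its magnesium phenoxide) | OCc1c(OC)ccc(Br)c1O | intermediate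
3 | 3-bromo-2-hydroxy-6-methoxybenzaldehyde | O=Cc1c(OC)ccc(Br)c1O | intermediate
4 | 2,4-dimethoxybenzyl alcohol | COc1ccc(CO)c(OC)c1 | starting material
5 | 3-bromo-2-[(2,4-dimethoxyphenyl)methoxy]-6-methoxybenzaldehyde | O=Cc1c(OC)ccc(Br)c1OCc1ccc(OC)cc1OC | intermediate
6 | 1-bromo-3,5-dimethoxybenzene | COc1cc(Br)cc(OC)c1 | starting material
7 | 3,5-dimethoxyphenylmagnesium bromide (THF stock solution) | COc1cc([Mg]Br)cc(OC)c1 | intermediate
8 | rac-{3-bromo-2-[(2,4-dimethoxyphenyl)methoxy]-6-methoxyphenyl}(3,5-dimethoxyphenyl)methanol | OC(c1cc(OC)cc(OC)c1)c1c(OC)ccc(Br)c1OCc1ccc(OC)cc1OC | intermediate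
9 | {3-bromo-2-[(2,4-dimethoxyphenyl)methoxy]-6-methoxyphenyl}(3,5-dimethoxyphenyl)methanone | O=C(c1cc(OC)cc(OC)c1)c1c(OC)ccc(Br)c1OCc1ccc(OC)cc1OC | intermediate
10 | hydrazone of 9 (E/Z mixture) | NN=C(c1cc(OC)cc(OC)c1)c1c(OC)ccc(Br)c1OCc1ccc(OC)cc1OC | intermediate
11 | 1-bromo-3-[diazo(3,5-dimethoxyphenyl)methyl]-2-[(2,4-dimethoxyphenyl)methoxy]-4-methoxybenzene | [N-]=[N+]=C(c1cc(OC)cc(OC)c1)c1c(OC)ccc(Br)c1OCc1ccc(OC)cc1OC | intermediate
12 | (2R,3S)-7-bromo-2-(2,4-dimethoxyphenyl)-3-(3,5-dimethoxyphenyl)-4-methoxy-2,3-dihydro-1-benzofuran (cis) | Brc1ccc(OC)c2c1O[C@@H](c1ccc(OC)cc1OC)[C@H]2c1cc(OC)cc(OC)c1 | intermediate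
13 | 7-lithio derivative of 12 (lithium in place of bromine, 2R,3S) | [Li]c1ccc(OC)c2c1O[C@@H](c1ccc(OC)cc1OC)[C@H]2c1cc(OC)cc(OC)c1 | intermediate
14 | (2R,3S)-2-(2,4-dimethoxyphenyl)-3-(3,5-dimethoxyphenyl)-4-methoxy-2,3-dihydro-1-benzofuran-7-carbaldehyde | O=Cc1ccc(OC)c2c1O[C@@H](c1ccc(OC)cc1OC)[C@H]2c1cc(OC)cc(OC)c1 | intermediate
15 | [(2R,3S)-2-(2,4-dimethoxyphenyl)-3-(3,5-dimethoxyphenyl)-4-methoxy-2,3-dihydro-1-benzofuran-7-yl]methanol | OCc1ccc(OC)c2c1O[C@@H](c1ccc(OC)cc1OC)[C@H]2c1cc(OC)cc(OC)c1 | intermediate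
16 | 4-bromo-2,6-dimethoxybenzaldehyde | COc1cc(Br)cc(OC)c1C=O | starting material
17 | rac-(4-bromo-2,6-dimethoxyphenyl)(3,5-dimethoxyphenyl)methanol | OC(c1cc(OC)cc(OC)c1)c1c(OC)cc(Br)cc1OC | intermediate
18 | (4-bromo-2,6-dimethoxyphenyl)(3,5-dimethoxyphenyl)methanone | O=C(c1cc(OC)cc(OC)c1)c1c(OC)cc(Br)cc1OC | intermediate
19 | (4-bromo-2-hydroxy-6-methoxyphenyl)(3,5-dimethoxyphenyl)methanone | O=C(c1cc(OC)cc(OC)c1)c1c(O)cc(Br)cc1OC | intermediate
20 | (4-bromo-2-{[(2R,3S)-2-(2,4-dimethoxyphenyl)-3-(3,5-dimethoxyphenyl)-4-methoxy-2,3-dihydro-1-benzofuran-7-yl]methoxy}-6-methoxyphenyl)(3,5-dimethoxyphenyl)methanone | O=C(c1cc(OC)cc(OC)c1)c1c(OC)cc(Br)cc1OCc1ccc(OC)c2c1O[C@@H](c1ccc(OC)cc1OC)[C@H]2c1cc(OC)cc(OC)c1 | intermediate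
21 | hydrazone of 20 (E/Z mixture) | NN=C(c1cc(OC)cc(OC)c1)c1c(OC)cc(Br)cc1OCc1ccc(OC)c2c1O[C@@H](c1ccc(OC)cc1OC)[C@H]2c1cc(OC)cc(OC)c1 | intermediate
22 | (2R,3S)-7-({5-bromo-2-[diazo(3,5-dimethoxyphenyl)methyl]-3-methoxyphenoxy}methyl)-2-(2,4-dimethoxyphenyl)-3-(3,5-dimethoxyphenyl)-4-methoxy-2,3-dihydro-1-benzofuran | [N-]=[N+]=C(c1cc(OC)cc(OC)c1)c1c(OC)cc(Br)cc1OCc1ccc(OC)c2c1O[C@@H](c1ccc(OC)cc1OC)[C@H]2c1cc(OC)cc(OC)c1 | intermediate
23 | (2R,3S)-6-bromo-2-[(2R,3S)-2-(2,4-dimethoxyphenyl)-3-(3,5-dimethoxyphenyl)-4-methoxy-2,3-dihydro-1-benzofuran-7-yl]-3-(3,5-dimethoxyphenyl)-4-methoxy-2,3-dihydro-1-benzofuran (both rings cis) | Brc1cc(OC)c2c(c1)O[C@@H](c1ccc(OC)c3c1O[C@@H](c1ccc(OC)cc1OC)[C@H]3c1cc(OC)cc(OC)c1)[C@H]2c1cc(OC)cc(OC)c1 | intermediate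
24 | (2S,3S)-6-bromo-2-[(2S,3S)-2-(2,4-dimethoxyphenyl)-3-(3,5-dimethoxyphenyl)-4-methoxy-2,3-dihydro-1-benzofuran-7-yl]-3-(3,5-dimethoxyphenyl)-4-methoxy-2,3-dihydro-1-benzofuran (both rings trans) | Brc1cc(OC)c2c(c1)O[C@H](c1ccc(OC)c3c1O[C@H](c1ccc(OC)cc1OC)[C@H]3c1cc(OC)cc(OC)c1)[C@H]2c1cc(OC)cc(OC)c1 | intermediate
25 | 4-methoxystyrene | C=Cc1ccc(OC)cc1 | starting material
26 | nona-O-methylgnetumontanin B, (2S,3S)-2-[(2S,3S)-2-(2,4-dimethoxyphenyl)-3-(3,5-dimethoxyphenyl)-4-methoxy-2,3-dihydro-1-benzofuran-7-yl]-3-(3,5-dimethoxyphenyl)-4-methoxy-6-[(E)-2-(4-methoxyphenyl)ethenyl]-2,3-dihydro-1-benzofuran | COc1ccc(/C=C/c2cc(OC)c3c(c2)O[C@H](c2ccc(OC)c4c2O[C@H](c2ccc(OC)cc2OC)[C@H]4c2cc(OC)cc(OC)c2)[C@H]3c2cc(OC)cc(OC)c2)cc1 | intermediate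
27 | gnetumontanin B (2S,3S,2′S,3′S; E) | Oc1ccc(/C=C/c2cc(O)c3c(c2)O[C@H](c2ccc(O)c4c2O[C@H](c2ccc(O)cc2O)[C@H]4c2cc(O)cc(O)c2)[C@H]3c2cc(O)cc(O)c2)cc1 | target

**Count and risks**

Total step count: 17. Longest linear sequence: 13 steps (steps 1, 2, 4–8 and 12–17, from 2-bromo-5-methoxyphenol); step 3 supplies the Grignard reagent for steps 4 and 9, and steps 9–11 form the ring A branch.

Steps most likely to fail:

Step 6. The condensation may stall because both faces of the carbonyl are screened by ortho oxygen substituents (one of them buttressed by the neighbouring bromine), and long heating invites azine formation or loss of the benzyl ether. Fallback: setting out from ketone 9, the carbonyl would be condensed with 1,2-bis(tert-butyldimethylsilyl)hydrazine under Sc(OTf)3 catalysis (neat or in CHCl3, 60–100 °C), a condensation made irreversible by silanol formation, to give the N-tert-butyldimethylsilyl hydrazone of 9 F1; TBAF (THF, 0 °C) then removes silicon and the route is rejoined at hydrazone 10.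

Step 15. Equilibration may be incomplete, the benzylic cations may lose the C3 or C3′ proton and re-protonate with erosion of configuration, or they may be captured between molecules by the electron-rich dimethoxyphenyl rings. Fallback: setting out from bis-cis bromide 23, the Heck reaction with 25 would be run first under the conditions of step 16 to give the bis-cis nonamethyl ether F2. BBr3 (CH2Cl2, −78 °C → rt) then removes the methyl groups; the ortho and para oxygens so freed let the two benzylic C–O bonds open through neutral quinone methides and re-close to the trans rings, so the route is rejoined at target 27.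

Step 17. Prolonged contact of the electron-rich stilbene with BBr3 and HBr may cause protonation of the alkene and oligomerisation before all nine ethers are cleaved. Fallback: setting out from bromide 24, before the stilbene exists, BBr3 would give the octaphenol bromide F3, which is peracetylated (Ac2O, pyridine) to the octaacetate bromide F4. A Heck reaction with 4-acetoxystyrene (Pd2(dba)3, [HP(t-Bu)3]BF4, Cy2NMe, dioxane) gives the nonaacetate of gnetumontanin B F5, and mild methanolysis (K2CO3, MeOH, 0 °C) rejoins the route at 27.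

**Further compounds**

F1 | step 6 | N-tert-butyldimethylsilyl hydrazone of 9 | CC(C)(C)[Si](C)(C)NN=C(c1cc(OC)cc(OC)c1)c1c(OC)ccc(Br)c1OCc1ccc(OC)cc1OC
F2 | step 15 | (2R,3S)-2-[(2R,3S)-2-(2,4-dimethoxyphenyl)-3-(3,5-dimethoxyphenyl)-4-methoxy-2,3-dihydro-1-benzofuran-7-yl]-3-(3,5-dimethoxyphenyl)-4-methoxy-6-[(E)-2-(4-methoxyphenyl)ethenyl]-2,3-dihydro-1-benzofuran (both rings cis) | COc1ccc(/C=C/c2cc(OC)c3c(c2)O[C@@H](c2ccc(OC)c4c2O[C@@H](c2ccc(OC)cc2OC)[C@H]4c2cc(OC)cc(OC)c2)[C@H]3c2cc(OC)cc(OC)c2)cc1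
F3 | step 17 | (2S,3S)-6-bromo-2-[(2S,3S)-2-(2,4-dihydroxyphenyl)-3-(3,5-dihydroxyphenyl)-4-hydroxy-2,3-dihydro-1-benzofuran-7-yl]-3-(3,5-dihydroxyphenyl)-2,3-dihydro-1-benzofuran-4-ol | Brc1cc(O)c2c(c1)O[C@H](c1ccc(O)c3c1O[C@H](c1ccc(O)cc1O)[C@H]3c1cc(O)cc(O)c1)[C@H]2c1cc(O)cc(O)c1
F4 | step 17 | octaacetate of F3 | Brc1cc(OC(C)=O)c2c(c1)O[C@H](c1ccc(OC(C)=O)c3c1O[C@H](c1ccc(OC(C)=O)cc1OC(C)=O)[C@H]3c1cc(OC(C)=O)cc(OC(C)=O)c1)[C@H]2c1cc(OC(C)=O)cc(OC(C)=O)c1
F5 | step 17 | nonaacetate of gnetumontanin B | CC(=O)Oc1ccc(/C=C/c2cc(OC(C)=O)c3c(c2)O[C@H](c2ccc(OC(C)=O)c4c2O[C@H](c2ccc(OC(C)=O)cc2OC(C)=O)[C@H]4c2cc(OC(C)=O)cc(OC(C)=O)c2)[C@H]3c2cc(OC(C)=O)cc(OC(C)=O)c2)cc1
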